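The route rests on disconnecting C1–C10. Ring B (C5–C10), with its C7 oxygen, the C17 methyl on C8, the chain on C9 and the C20 methyl on C10, is treated as a 2,4-dimethylphenol whose carbon para to oxygen is C10. In one operation the phenoxide carbon C10 displaces a C1 sulfonate on the arm attached at C5, which closes ring A, creates the quaternary stereocentre C10 and leaves a cross-conjugated dienone ready for stepwise reduction. The precursor is a pentasubstituted 6-bromophenol whose C5 arm carries the C4 quaternary centre, a C2 silyl ether and a C1 tosylate; the arm's two stereocentres come from a glycidyl ether and a lactone arylation.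

Key step: step 15

Remark: labdane numbering is used; β is the face of the C20 methyl and C19 is the 4β carbon. The target is read as 19-acetoxy-2α,7α-dihydroxy-14,15-dinorlabd-8(17)-en-13-one with 5α-H, 9α-H and 10β-methyl (2R,4S,5R,7R,9R,10S).
Abbreviations: R = 2-(2-methyl-1,3-dioxolan-2-yl)ethyl; TBS = tert-butyldimethylsilyl; TIPS = triisopropylsilyl; Ts = 4-methylbenzenesulfonyl; Bn = benzyl.

Step 1
Reactants: 1 2-bromo-1,3-dimethylbenzene; 2 2-(2-bromoethyl)-2-methyl-1,3-dioxolane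
Product: 4 2-[2-(2,6-dimethylphenyl)ethyl]-2-methyl-1,3-dioxolane, via alkylzinc bromide 3 (not isolated)
Conditions: 2, Zn dust, LiCl, THF, 40 °C; then 1, Pd(OAc)2 (2 mol%), SPhos (4 mol%), 60 °C
Reagents that add atoms: none
Why: Zinc insertion into the primary bromide followed by Negishi coupling with a bulky biarylphosphine–palladium catalyst should tolerate both ortho methyl groups and the ketal.

Step 2
Reactants: 4 2-[2-(2,6-dimethylphenyl)ethyl]-2-methyl-1,3-dioxolane
Product: 5 2-[2-(3-bromo-2,6-dimethylphenyl)ethyl]-2-methyl-1,3-dioxolane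
Conditions: NBS (1.05 equiv), MeCN, 20 °C, dark
Reagents that add atoms: N-bromosuccinimide, O=C1CCC(=O)N1Br
Why: Electrophilic aromatic bromination under neutral conditions should enter ortho to one methyl and para to the other (two equivalent sites, the future C5), and the first bromine slows a second substitution.

Step 3
Reactants: 6 diethyl methylmalonate; 7 (S)-benzyl glycidyl ether
Product: 8 ethyl (5S)-5-[(benzyloxy)methyl]-3-methyl-2-oxotetrahydrofuran-3-carboxylate (both C3 epimers)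
Conditions: NaOEt (0.3 equiv), EtOH, reflux
Reagents that add atoms: none
Why: The malonate anion opens the epoxide at its terminal carbon (SN2) and the alkoxide lactonises onto one ester, so the carbinol centre (future C2) is carried over from the epoxide unchanged.

Step 4
Reactants: 8 ethyl (5S)-5-[(benzyloxy)methyl]-3-methyl-2-oxotetrahydrofuran-3-carboxylate
Product: 9 (5S)-5-[(benzyloxy)methyl]-3-methyldihydrofuran-2(3H)-one (both C3 epimers)
Conditions: LiCl, DMSO, H2O, 150 °C
Reagents that add atoms: none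
Why: Krapcho dealkoxycarbonylation removes the ester, and the C3 mixture is of no consequence because this centre becomes an enolate in the next step.

Step 5
Reactants: 9 (5S)-5-[(benzyloxy)methyl]-3-methyldihydrofuran-2(3H)-one; 5 2-[2-(3-bromo-2,6-dimethylphenyl)ethyl]-2-methyl-1,3-dioxolane
Product: 11 (3S,5S)-5-[(benzyloxy)methyl]-3-(2,4-dimethyl-3-R-phenyl)-3-methyldihydrofuran-2(3H)-one, via chlorozinc enolate 10 (not isolated)
Conditions: 9, LiN(SiMe3)2, THF, −78 °C; ZnCl2, −78 → 20 °C; then 5, Pd(dba)2 (3 mol%), P(t-Bu)3 (6 mol%), 50 °C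
Reagents that add atoms: none
Why: Palladium-catalysed α-arylation of the zinc enolate of an α-methyl-γ-butyrolactone builds the quaternary C4, and the aryl group should enter on the enolate face anti to the C5 benzyloxymethyl group, giving the 3,5-trans lactone with the C4/C2 relationship of the target.

Step 6
Reactants: 11 (3S,5S)-5-[(benzyloxy)methyl]-3-(2,4-dimethyl-3-R-phenyl)-3-methyldihydrofuran-2(3H)-one
Product: 12 (3S,5S)-5-[(benzyloxy)methyl]-3-(5-bromo-2,4-dimethyl-3-R-phenyl)-3-methyldihydrofuran-2(3H)-one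
Conditions: NBS (1.05 equiv), MeCN, 0 → 20 °C, dark
Reagents that add atoms: N-bromosuccinimide, O=C1CCC(=O)N1Br
Why: Electrophilic bromination of the tetra-alkylbenzene should go to C7 (ortho to the C8 methyl, para to the C10 methyl), because the only other free site, C6, is shielded by the adjacent quaternary carbon.

Step 7
Reactants: 12 (3S,5S)-5-[(benzyloxy)methyl]-3-(5-bromo-2,4-dimethyl-3-R-phenyl)-3-methyldihydrofuran-2(3H)-one
Product: 14 (3S,5S)-5-[(benzyloxy)methyl]-3-(5-hydroxy-2,4-dimethyl-3-R-phenyl)-3-methyldihydrofuran-2(3H)-one, via aryl pinacol boronate 13 (not isolated)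
Conditions: B2pin2, Pd(dppf)Cl2 (3 mol%), KOAc, dioxane, 90 °C; then 30% H2O2, aq. NaHCO3, THF, 0 → 20 °C
Reagents that add atoms: hydrogen peroxide, OO
Why: Miyaura borylation followed by oxidation of the C–B bond turns the aryl bromide into the C7 phenol without touching the lactone, benzyl ether or ketal.

Step 8
Reactants: 14 (3S,5S)-5-[(benzyloxy)methyl]-3-(5-hydroxy-2,4-dimethyl-3-R-phenyl)-3-methyldihydrofuran-2(3H)-one
Product: 15 (2S,4S)-5-(benzyloxy)-2-(5-hydroxy-2,4-dimethyl-3-R-phenyl)-2-methylpentane-1,4-diol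
Conditions: LiAlH4, THF, 0 °C; aq. potassium sodium tartrate
Reagents that add atoms: none
Why: Hydride reduction of the lactone gives the primary C19 and secondary C2 hydroxyls without touching either stereocentre.

Step 9
Reactants: 15 (2S,4S)-5-(benzyloxy)-2-(5-hydroxy-2,4-dimethyl-3-R-phenyl)-2-methylpentane-1,4-diol
Product: 16 (2S,4S)-1-(benzyloxy)-5-(TBS-oxy)-4-[5-(TBS-oxy)-2,4-dimethyl-3-R-phenyl]-4-methylpentan-2-ol
Conditions: TBSCl (2.1 equiv), imidazole, CH2Cl2, 0 °C
Reagents that add atoms: tert-butyldimethylsilyl chloride, CC(C)(C)[Si](C)(C)Cl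
Why: Silylation with the chloride should take the phenol and the primary C19 hydroxyl well before the secondary C2 hydroxyl, which differentiates the two alcohols of the diol.

Step 10
Reactants: 16 (2S,4S)-1-(benzyloxy)-5-(TBS-oxy)-4-[5-(TBS-oxy)-2,4-dimethyl-3-R-phenyl]-4-methylpentan-2-ol
Product: 17 the C2 TIPS ether of 16
Conditions: TIPSOTf, 2,6-lutidine, CH2Cl2, 0 °C
Reagents that add atoms: triisopropylsilyl trifluoromethanesulfonate, CC(C)[Si](C(C)C)(C(C)C)OS(=O)(=O)C(F)(F)F
Why: The silyl triflate silylates the remaining secondary alcohol and gives an ether that outlasts the primary TBS ether under acid later.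

Step 11
Reactants: 17 the C2 TIPS ether of 16
Product: 18 (2S,4S)-5-(TBS-oxy)-4-[5-(TBS-oxy)-2,4-dimethyl-3-R-phenyl]-4-methyl-2-(TIPS-oxy)pentan-1-ol
Conditions: H2 (1 atm), Pd/C, EtOAc, 20 °C
Reagents that add atoms: none
Why: Hydrogenolysis removes the only benzyl ether at a stage with no aryl halide present, while silyl ethers and the ketal are inert in a neutral aprotic solvent.

Step 12
Reactants: 18 (2S,4S)-5-(TBS-oxy)-4-[5-(TBS-oxy)-2,4-dimethyl-3-R-phenyl]-4-methyl-2-(TIPS-oxy)pentan-1-ol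
Product: 19 the C1 4-methylbenzenesulfonate of 18
Conditions: TsCl, Et3N, DMAP (cat.), CH2Cl2, 0 → 20 °C
Reagents that add atoms: 4-methylbenzenesulfonyl chloride, Cc1ccc(cc1)S(=O)(=O)Cl
Why: Sulfonylation of the only free hydroxyl installs the C1 nucleofuge while the phenol is still masked, so no aryl sulfonate can form.

Step 13
Reactants: 19 the C1 4-methylbenzenesulfonate of 18
Product: 20 (2S,4S)-5-(TBS-oxy)-4-(5-hydroxy-2,4-dimethyl-3-R-phenyl)-4-methyl-2-(TIPS-oxy)pentyl 4-methylbenzenesulfonate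
Conditions: KHF2, MeOH, 20 °C
Reagents that add atoms: none
Why: Bifluoride cleaves the aryl silyl ether much faster than alkyl silyl ethers, and its acidity keeps the phenol protonated so that it cannot cyclise before C6 is blocked.

Step 14
Reactants: 20 (2S,4S)-5-(TBS-oxy)-4-(5-hydroxy-2,4-dimethyl-3-R-phenyl)-4-methyl-2-(TIPS-oxy)pentyl 4-methylbenzenesulfonate
Product: 21 (2S,4S)-4-(2-bromo-3-hydroxy-4,6-dimethyl-5-R-phenyl)-5-(TBS-oxy)-4-methyl-2-(TIPS-oxy)pentyl 4-methylbenzenesulfonate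
Conditions: NBS (1.0 equiv), i-Pr2NH (10 mol%), CH2Cl2, 0 °C
Reagents that add atoms: N-bromosuccinimide, O=C1CCC(=O)N1Br
Why: Amine-promoted ortho-bromination of the phenol can only end at C6, the single unsubstituted ring position, and gives the blocking group for the dearomatisation.

Step 15
Reactants: 21 (2S,4S)-4-(2-bromo-3-hydroxy-4,6-dimethyl-5-R-phenyl)-5-(TBS-oxy)-4-methyl-2-(TIPS-oxy)pentyl 4-methylbenzenesulfonate
Product: 23 6-bromo-13,13-(ethylenedioxy)-19-(TBS-oxy)-2α-(TIPS-oxy)-14,15-dinorlabda-5,8-dien-7-one (10β-methyl), via potassium phenoxide 22 (not isolated)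
Conditions: KOtBu (1.05 equiv), t-BuOH/THF (0.01 M), 20 → 60 °C
Reagents that add atoms: none
Why: KOtBu deprotonates the phenol and the ambident phenoxide attacks the primary C1 sulfonate through its para carbon C10 in an intramolecular SN2 displacement, which removes aromaticity and leaves the C7 carbonyl of a 2,5-cyclohexadienone; the closest known reaction type is the base-mediated intramolecular para C-alkylation of phenols to fused cyclohexadienones. Ring A (C1–C5, C10) closes in the 6-exo-tet mode. The new quaternary stereocentre C10 is controlled by the tether stereocentres C2 and C4: in the chair-like transition state the C10 methyl is axial, and only attack on the arene face that gives the 10β-methyl isomer keeps the C2 silyloxy group equatorial and has the C19 arm alone, instead of the C18 methyl plus the silyloxy group, syn-axial to it. The step needs C- over O-alkylation, para over ortho attack and substitution over elimination: the oxygen cannot reach C1 through the meta-attached arm, the ortho carbon C6 carries bromine, and near-stoichiometric base at high dilution in tert-butanol leaves the weakly basic, hydrogen-bonded phenoxide as the only base.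

Step 16
Reactants: 23 6-bromo-13,13-(ethylenedioxy)-19-(TBS-oxy)-2α-(TIPS-oxy)-14,15-dinorlabda-5,8-dien-7-one
Product: 24 13,13-(ethylenedioxy)-19-(TBS-oxy)-2α-(TIPS-oxy)-14,15-dinor-5α-labd-8-en-7-one
Conditions: Li, NH3(l)/THF, t-BuOH (2 equiv), −78 °C; isoprene, then NH4Cl
Reagents that add atoms: none
Why: Dissolving-metal (Birch-type) reduction cleaves the vinylic C–Br bond and should reduce the less alkylated enone arm C5=C6 first, with axial protonation of C5 anti to the C10 methyl setting the trans ring fusion; the reaction stops at the cross-conjugated dienolate, which gives the C8=C9 enone on quenching.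

Step 17
Reactants: 24 13,13-(ethylenedioxy)-19-(TBS-oxy)-2α-(TIPS-oxy)-14,15-dinor-5α-labd-8-en-7-one
Product: 26 13,13-(ethylenedioxy)-19-(TBS-oxy)-2α-(TIPS-oxy)-14,15-dinorlabd-7-en-7-yl trifluoromethanesulfonate (9α-H), via lithium enolate 25 (not isolated)
Conditions: Li, NH3(l)/THF, t-BuOH (1 equiv), −78 → −33 °C; isoprene; NH3 removed; PhNTf2, THF, 0 → 20 °C
Reagents that add atoms: N-phenylbis(trifluoromethanesulfonimide), O=S(=O)(N(c1ccccc1)S(=O)(=O)C(F)(F)F)C(F)(F)F
Why: Conjugate reduction of the enone by lithium in ammonia protonates C9 axially (9α-H, equatorial side chain) and leaves the regiodefined C7=C8 enolate, which is trapped on oxygen as the enol triflate.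

Step 18
Reactants: 26 13,13-(ethylenedioxy)-19-(TBS-oxy)-2α-(TIPS-oxy)-14,15-dinorlabd-7-en-7-yl trifluoromethanesulfonate
Product: 27 13,13-(ethylenedioxy)-19-(TBS-oxy)-2α-(TIPS-oxy)-14,15-dinorlabd-7-ene
Conditions: Pd(OAc)2 (5 mol%), PPh3 (10 mol%), HCO2H, n-Bu3N, DMF, 60 °C
Reagents that add atoms: none
Why: Palladium-catalysed formate reduction of the enol triflate replaces the triflate by hydrogen without moving the C7=C8 double bond.

Step 19
Reactants: 27 13,13-(ethylenedioxy)-19-(TBS-oxy)-2α-(TIPS-oxy)-14,15-dinorlabd-7-ene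
Product: 28 19-hydroxy-2α-(TIPS-oxy)-14,15-dinorlabd-7-en-13-one
Conditions: 1 M HCl, THF, 20 °C
Reagents that add atoms: water, O
Why: Dilute aqueous acid hydrolyses the primary TBS ether and the dioxolane, while the far more acid-stable secondary TIPS ether keeps C2 protected.

Step 20
Reactants: 28 19-hydroxy-2α-(TIPS-oxy)-14,15-dinorlabd-7-en-13-one
Product: 29 19-acetoxy-2α-(TIPS-oxy)-14,15-dinorlabd-7-en-13-one
Conditions: Ac2O, pyridine, DMAP (cat.), CH2Cl2, 20 °C
Reagents that add atoms: acetic anhydride, CC(=O)OC(C)=O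
Why: Acylation of the only free hydroxyl places the acetate on C19 without any selectivity question.

Step 21
Reactants: 29 19-acetoxy-2α-(TIPS-oxy)-14,15-dinorlabd-7-en-13-one
Product: 31 19-acetoxy-7α-hydroxy-2α-(TIPS-oxy)-14,15-dinorlabd-8(17)-en-13-one, via allylic hydroperoxide 30 (not isolated)
Conditions: O2, visible light, tetraphenylporphyrin (cat.), CH2Cl2, 0 °C; then PPh3, 0 → 20 °C
Reagents that add atoms: dioxygen, O=O
Why: In the Schenck ene reaction singlet oxygen should add to C7 from the α face, opposite the axial C10 methyl, taking a hydrogen from the C17 methyl to give the exocyclic alkene, and phosphine reduction of the hydroperoxide keeps the 7α configuration.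

Step 22
Reactants: 31 19-acetoxy-7α-hydroxy-2α-(TIPS-oxy)-14,15-dinorlabd-8(17)-en-13-one
Product: 32 19-acetoxy-2α,7α-dihydroxy-14,15-dinorlabd-8(17)-en-13-one
Conditions: HF·pyridine, pyridine/THF, 0 → 20 °C
Reagents that add atoms: none
Why: Buffered fluoride removes the silyl ether without hydrolysing the acetate or ionising the allylic alcohol.

Compound list
1 | 2-bromo-1,3-dimethylbenzene | Cc1cccc(C)c1Br | starting material
2 | 2-(2-bromoethyl)-2-methyl-1,3-dioxolane | CC1(CCBr)OCCO1 | starting material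
3 | [2-(2-methyl-1,3-dioxolan-2-yl)ethyl]zinc bromide | CC1(CC[Zn]Br)OCCO1 | intermediate
4 | 2-[2-(2,6-dimethylphenyl)ethyl]-2-methyl-1,3-dioxolane | Cc1cccc(C)c1CCC1(C)OCCO1 | intermediate
5 | 2-[2-(3-bromo-2,6-dimethylphenyl)ethyl]-2-methyl-1,3-dioxolane | Cc1c(CCC2(C)OCCO2)c(C)ccc1Br | intermediate
6 | diethyl methylmalonate | CCOC(=O)C(C)C(=O)OCC | starting material
7 | (S)-benzyl glycidyl ether | C1[C@H](O1)COCc2ccccc2 | starting material
8 | ethyl (5S)-5-[(benzyloxy)methyl]-3-methyl-2-oxotetrahydrofuran-3-carboxylate, C3 epimers | CCOC(=O)C1(C)C[C@@H](COCc2ccccc2)OC1=O | intermediate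
9 | (5S)-5-[(benzyloxy)methyl]-3-methyldihydrofuran-2(3H)-one, C3 epimers | CC1C[C@@H](COCc2ccccc2)OC1=O | intermediate
10 | chlorozinc enolate of 9 | Cl[Zn]OC1=C(C)C[C@@H](COCc2ccccc2)O1 | intermediate
11 | (3S,5S)-5-[(benzyloxy)methyl]-3-(2,4-dimethyl-3-R-phenyl)-3-methyldihydrofuran-2(3H)-one | Cc1c(CCC2(C)OCCO2)c(C)ccc1[C@]3(C)C[C@@H](COCc4ccccc4)OC3=O | intermediate
12 | (3S,5S)-5-[(benzyloxy)methyl]-3-(5-bromo-2,4-dimethyl-3-R-phenyl)-3-methyldihydrofuran-2(3H)-one | Cc1c(CCC2(C)OCCO2)c(C)c(Br)cc1[C@]3(C)C[C@@H](COCc4ccccc4)OC3=O | intermediate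
13 | aryl pinacol boronate corresponding to 12 (Bpin at C7) | Cc1c(CCC2(C)OCCO2)c(C)c(B5OC(C)(C)C(C)(C)O5)cc1[C@]3(C)C[C@@H](COCc4ccccc4)OC3=O | intermediate
14 | (3S,5S)-5-[(benzyloxy)methyl]-3-(5-hydroxy-2,4-dimethyl-3-R-phenyl)-3-methyldihydrofuran-2(3H)-one | Cc1c(CCC2(C)OCCO2)c(C)c(O)cc1[C@]3(C)C[C@@H](COCc4ccccc4)OC3=O | intermediate
15 | (2S,4S)-5-(benzyloxy)-2-(5-hydroxy-2,4-dimethyl-3-R-phenyl)-2-methylpentane-1,4-diol | Cc1c(CCC2(C)OCCO2)c(C)c(O)cc1[C@@](C)(CO)C[C@H](O)COCc3ccccc3 | intermediate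
16 | (2S,4S)-1-(benzyloxy)-5-(TBS-oxy)-4-[5-(TBS-oxy)-2,4-dimethyl-3-R-phenyl]-4-methylpentan-2-ol | Cc1c(CCC2(C)OCCO2)c(C)c(O[Si](C)(C)C(C)(C)C)cc1[C@@](C)(CO[Si](C)(C)C(C)(C)C)C[C@H](O)COCc3ccccc3 | intermediate
17 | C2 TIPS ether of 16 | Cc1c(CCC2(C)OCCO2)c(C)c(O[Si](C)(C)C(C)(C)C)cc1[C@@](C)(CO[Si](C)(C)C(C)(C)C)C[C@H](O[Si](C(C)C)(C(C)C)C(C)C)COCc3ccccc3 | intermediate
18 | (2S,4S)-5-(TBS-oxy)-4-[5-(TBS-oxy)-2,4-dimethyl-3-R-phenyl]-4-methyl-2-(TIPS-oxy)pentan-1-ol | Cc1c(CCC2(C)OCCO2)c(C)c(O[Si](C)(C)C(C)(C)C)cc1[C@@](C)(CO[Si](C)(C)C(C)(C)C)C[C@H](O[Si](C(C)C)(C(C)C)C(C)C)CO | intermediate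
19 | C1 4-methylbenzenesulfonate of 18 | Cc1c(CCC2(C)OCCO2)c(C)c(O[Si](C)(C)C(C)(C)C)cc1[C@@](C)(CO[Si](C)(C)C(C)(C)C)C[C@H](O[Si](C(C)C)(C(C)C)C(C)C)COS(=O)(=O)c3ccc(C)cc3 | intermediate
20 | (2S,4S)-5-(TBS-oxy)-4-(5-hydroxy-2,4-dimethyl-3-R-phenyl)-4-methyl-2-(TIPS-oxy)pentyl 4-methylbenzenesulfonate | Cc1c(CCC2(C)OCCO2)c(C)c(O)cc1[C@@](C)(CO[Si](C)(C)C(C)(C)C)C[C@H](O[Si](C(C)C)(C(C)C)C(C)C)COS(=O)(=O)c3ccc(C)cc3 | intermediate
21 | (2S,4S)-4-(2-bromo-3-hydroxy-4,6-dimethyl-5-R-phenyl)-5-(TBS-oxy)-4-methyl-2-(TIPS-oxy)pentyl 4-methylbenzenesulfonate (key-step precursor) | Cc1c(CCC2(C)OCCO2)c(C)c(O)c(Br)c1[C@@](C)(CO[Si](C)(C)C(C)(C)C)C[C@H](O[Si](C(C)C)(C(C)C)C(C)C)COS(=O)(=O)c3ccc(C)cc3 | intermediate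
22 | potassium phenoxide of 21 | Cc1c(CCC2(C)OCCO2)c(C)c([O-])c(Br)c1[C@@](C)(CO[Si](C)(C)C(C)(C)C)C[C@H](O[Si](C(C)C)(C(C)C)C(C)C)COS(=O)(=O)c3ccc(C)cc3.[K+] | intermediate
23 | 6-bromo-13,13-(ethylenedioxy)-19-(TBS-oxy)-2α-(TIPS-oxy)-14,15-dinorlabda-5,8-dien-7-one (key-step product) | O=C1C(Br)=C2[C@@](C)(CO[Si](C)(C)C(C)(C)C)C[C@H](O[Si](C(C)C)(C(C)C)C(C)C)C[C@]2(C)C(CCC3(C)OCCO3)=C1C | intermediate
24 | 13,13-(ethylenedioxy)-19-(TBS-oxy)-2α-(TIPS-oxy)-14,15-dinor-5α-labd-8-en-7-one | O=C1C[C@H]2[C@@](C)(CO[Si](C)(C)C(C)(C)C)C[C@H](O[Si](C(C)C)(C(C)C)C(C)C)C[C@]2(C)C(CCC3(C)OCCO3)=C1C | intermediate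
25 | lithium C7=C8 enolate from 24 (9α-H) | CC1=C([O-])C[C@H]2[C@@](C)(CO[Si](C)(C)C(C)(C)C)C[C@H](O[Si](C(C)C)(C(C)C)C(C)C)C[C@]2(C)[C@H]1CCC3(C)OCCO3.[Li+] | intermediate
26 | 13,13-(ethylenedioxy)-19-(TBS-oxy)-2α-(TIPS-oxy)-14,15-dinorlabd-7-en-7-yl trifluoromethanesulfonate | CC1=C(OS(=O)(=O)C(F)(F)F)C[C@H]2[C@@](C)(CO[Si](C)(C)C(C)(C)C)C[C@H](O[Si](C(C)C)(C(C)C)C(C)C)C[C@]2(C)[C@H]1CCC3(C)OCCO3 | intermediate
27 | 13,13-(ethylenedioxy)-19-(TBS-oxy)-2α-(TIPS-oxy)-14,15-dinorlabd-7-ene | CC1=CC[C@H]2[C@@](C)(CO[Si](C)(C)C(C)(C)C)C[C@H](O[Si](C(C)C)(C(C)C)C(C)C)C[C@]2(C)[C@H]1CCC3(C)OCCO3 | intermediate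
28 | 19-hydroxy-2α-(TIPS-oxy)-14,15-dinorlabd-7-en-13-one | CC1=CC[C@H]2[C@@](C)(CO)C[C@H](O[Si](C(C)C)(C(C)C)C(C)C)C[C@]2(C)[C@H]1CCC(C)=O | intermediate
29 | 19-acetoxy-2α-(TIPS-oxy)-14,15-dinorlabd-7-en-13-one | CC1=CC[C@H]2[C@@](C)(COC(C)=O)C[C@H](O[Si](C(C)C)(C(C)C)C(C)C)C[C@]2(C)[C@H]1CCC(C)=O | intermediate
30 | 19-acetoxy-7α-hydroperoxy-2α-(TIPS-oxy)-14,15-dinorlabd-8(17)-en-13-one | C=C1[C@H](OO)C[C@H]2[C@@](C)(COC(C)=O)C[C@H](O[Si](C(C)C)(C(C)C)C(C)C)C[C@]2(C)[C@H]1CCC(C)=O | intermediate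
31 | 19-acetoxy-7α-hydroxy-2α-(TIPS-oxy)-14,15-dinorlabd-8(17)-en-13-one | C=C1[C@H](O)C[C@H]2[C@@](C)(COC(C)=O)C[C@H](O[Si](C(C)C)(C(C)C)C(C)C)C[C@]2(C)[C@H]1CCC(C)=O | intermediate
32 | 19-acetoxy-2α,7α-dihydroxy-14,15-dinorlabd-8(17)-en-13-one (CNP0139304.2) | C=C1[C@H](O)C[C@H]2[C@@](C)(COC(C)=O)C[C@H](O)C[C@]2(C)[C@H]1CCC(C)=O | target

Total step count: 22. Longest linear sequence: 20 steps (steps 1, 2 and 5–22 from 2-bromo-1,3-dimethylbenzene; the lactone branch, steps 3, 4 and 5–22, is equally long).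

Steps most likely to fail

1. Step 15. Closure at the congested, methyl-bearing para carbon may be slow, so that elimination of the β-silyloxy sulfonate or intermolecular alkylation competes, and the face selectivity at C10 may be lower than the chair model predicts. The fallback replaces the sulfonate by a terminal epoxide, sets out from 16 and returns at 23. Hydrogenolysis of the benzyl ether of 16 (H2, Pd/C) gives the 1,2-diol F4. Tin-catalysed monosulfonylation of its primary hydroxyl (TsCl, Bu2SnO cat., Et3N) gives the hydroxy tosylate F5. K2CO3 in methanol closes the oxirane and cleaves the aryl silyl ether in the same flask, giving the phenol epoxide F6. NBS bromination at C6 gives the bromophenol epoxide F7. KOtBu in hot tert-butanol should then open the epoxide at its terminal carbon through the para carbon; this is the six-membered closure, and backside attack places the C2 oxygen equatorial in the forming chair. It delivers the 2α-hydroxy dienone F8, and TIPSOTf/2,6-lutidine converts F8 into 23.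

2. Step 5. Coupling at an aryl bromide with an ortho methyl group while a quaternary centre is formed may stall at the reductive elimination, giving protodehalogenated arene, or may show poor facial selectivity on the enolate. The fallback sets out from 5 and 7 and returns at 11. Decarboxylative palladium coupling of 5 with potassium 2-cyanopropanoate ([PdCl(C3H5)]2, SPhos, mesitylene, 140 °C) gives the 2-arylpropanenitrile F1. Its anion (LiN(iPr)2, THF, −78 °C) opens epoxide 7 at the terminal carbon to the γ-hydroxy nitrile F2, as both epimers at the new quaternary carbon. Base-induced closure to the iminolactone and hydrolysis with aqueous acetic acid give 11 together with its C3-epimeric lactone F3, which are separated by chromatography. This path forms the quaternary centre by alkylation instead of arylation and gives up the diastereocontrol.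

3. Step 16. The first electron-transfer reduction may protonate C9 instead of C5, that is, reduce the wrong enone arm first, which would misplace the enolate of step 17; over-reduction is the second concern. The fallback sets out from 23 and returns at 24. Heterogeneous hydrogenation (H2, Pd/C, Et3N, EtOAc) hydrogenolyses the vinylic bromide and should saturate only the trisubstituted C5=C6 bond, from the α face opposite the axial C19 and C20 groups, leaving the tetrasubstituted C8=C9 enone. Selection then rests on alkene substitution and not on the site of protonation of a radical anion. No new compound is made.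

Further compounds
F1 | step 5 | 2-(2,4-dimethyl-3-R-phenyl)propanenitrile (racemic) | Cc1c(CCC2(C)OCCO2)c(C)ccc1C(C)C#N
F2 | step 5 | (4S)-5-(benzyloxy)-2-(2,4-dimethyl-3-R-phenyl)-4-hydroxy-2-methylpentanenitrile (both C2 epimers) | Cc1c(CCC2(C)OCCO2)c(C)ccc1C(C)(C#N)C[C@H](O)COCc3ccccc3
F3 | step 5 | (3R,5S)-5-[(benzyloxy)methyl]-3-(2,4-dimethyl-3-R-phenyl)-3-methyldihydrofuran-2(3H)-one (C3 epimer of 11) | Cc1c(CCC2(C)OCCO2)c(C)ccc1[C@@]3(C)C[C@@H](COCc4ccccc4)OC3=O
F4 | step 15 | (2S,4S)-5-(TBS-oxy)-4-[5-(TBS-oxy)-2,4-dimethyl-3-R-phenyl]-4-methylpentane-1,2-diol | Cc1c(CCC2(C)OCCO2)c(C)c(O[Si](C)(C)C(C)(C)C)cc1[C@@](C)(CO[Si](C)(C)C(C)(C)C)C[C@H](O)CO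
F5 | step 15 | C1 4-methylbenzenesulfonate of F4 | Cc1c(CCC2(C)OCCO2)c(C)c(O[Si](C)(C)C(C)(C)C)cc1[C@@](C)(CO[Si](C)(C)C(C)(C)C)C[C@H](O)COS(=O)(=O)c3ccc(C)cc3
F6 | step 15 | 5-[(2S)-1-(TBS-oxy)-2-methyl-3-[(2S)-oxiran-2-yl]propan-2-yl]-2,4-dimethyl-3-R-phenol | Cc1c(CCC2(C)OCCO2)c(C)c(O)cc1[C@@](C)(CO[Si](C)(C)C(C)(C)C)C[C@H]3CO3
F7 | step 15 | 6-bromo derivative of F6 (bromine between the hydroxyl and the arm) | Cc1c(CCC2(C)OCCO2)c(C)c(O)c(Br)c1[C@@](C)(CO[Si](C)(C)C(C)(C)C)C[C@H]3CO3
F8 | step 15 | 6-bromo-13,13-(ethylenedioxy)-2α-hydroxy-19-(TBS-oxy)-14,15-dinorlabda-5,8-dien-7-one | O=C1C(Br)=C2[C@@](C)(CO[Si](C)(C)C(C)(C)C)C[C@H](O)C[C@]2(C)C(CCC3(C)OCCO3)=C1C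
F0 | step 16 | none | none
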